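**Assumption:** the target SMILES has no stereocentre and its alkene carries two identical methyl groups, so the compound is achiral and no stereocontrol is needed.

**Retrosynthetic overview**
1. Target 12 ⇐ triol acid 10 by acetylation of its only aliphatic OH (last step).
2. 10 ⇐ 9 ⇐ 8 ⇐ 6: double SN2 O-demethylation (methyl ester and ArOMe), CHO reduction, ortho-C-prenylation of the ring-B phenol.
3. 6 ⇐ 1 + 2: key disconnection at the diaryl ether C(ring A)–O bond, made by a new acyl-transfer/Smiles cascade. The phenol carbon of ring A is the electrophile, the acetonide oxygen of ring B the nucleophile, and acetone is lost; the carboxylate is trapped as the methyl ester.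
4. Rings: none is built. Both benzene rings are bought (1 and 2); only a transient spiro-dioxinone appears in the Smiles step.

**Route**

Step 1
Reactants: 1 5-hydroxy-2,2-dimethyl-4H-1,3-benzodioxin-4-one; 2 2-hydroxy-3-methoxy-5-methylbenzaldehyde; 3 iodomethane
Product: 6 methyl 2-(2-formyl-6-methoxy-4-methylphenoxy)-6-hydroxybenzoate, via depside aryl ester 4 (not isolated), via diaryl ether acid 5 (not isolated)
Conditions: 2 (1.3 equiv), KOt-Bu (1.25 equiv), DMSO, rt; 1 added slowly, 70 °C, N2 sweep (−acetone); then MeI (2 equiv), rt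
Reagents that add atoms: iodomethane 3, CI
Why: Proposed new method: the potassium phenoxide of 2 (the more acidic phenol, so the chelated 5-OH of 1 stays protonated and keeps activating the lactone carbonyl) opens the acylal-type ester of 1 by addition–elimination to give depside 4, the expelled hemiketal alkoxide loses acetone and unveils the ring-B phenoxide ortho to the new aryl ester, and this oxygen attacks the ester-bearing ipso carbon of ring A (activated by its ortho-formyl group) through a six-membered spiro-Meisenheimer transition state with carboxylate as leaving group, so the diaryl ether C–O bond forms in an irreversible Smiles rearrangement whose regiochemistry is unambiguous because the 2,6-dihydroxybenzoyl unit is symmetric; slow addition of 1 suppresses its self-condensation, and the carboxylate of 5 is then O-methylated (SN2) while the hydrogen-bonded phenol, with no base left, is not; the closest known reaction types are the base-induced Smiles rearrangement of depsides (aryl 2-hydroxybenzoates) to 2-aryloxybenzoic acids and the alkoxide ring-opening of 2,2-dimethylbenzodioxinones to salicylate esters, but as far as I know their merger into a one-flask deacetonative O-arylation has not been described.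

Step 2
Reactants: 6 methyl 2-(2-formyl-6-methoxy-4-methylphenoxy)-6-hydroxybenzoate; 7 1-bromo-3-methylbut-2-ene (prenyl bromide)
Product: 8 methyl 6-(2-formyl-6-methoxy-4-methylphenoxy)-2-hydroxy-3-(3-methylbut-2-en-1-yl)benzoate
Conditions: NaH (1.05 equiv), toluene, 0 °C → rt; 7 (1.3 equiv), rt → 45 °C
Reagents that add atoms: 1-bromo-3-methylbut-2-ene 7, CC(C)=CCBr
Why: In toluene the sodium phenoxide is a tight, ester-chelated ion pair, so SN2 alkylation occurs through carbon at the only free ortho position, which is also para to the aryloxy group (ortho-selective phenoxide C-prenylation); ring A has no free OH at this stage and cannot compete.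

Step 3
Reactants: 8 methyl 6-(2-formyl-6-methoxy-4-methylphenoxy)-2-hydroxy-3-(3-methylbut-2-en-1-yl)benzoate
Product: 9 methyl 2-hydroxy-6-[2-(hydroxymethyl)-6-methoxy-4-methylphenoxy]-3-(3-methylbut-2-en-1-yl)benzoate
Conditions: NaBH4 (0.6 equiv), MeOH–THF, 0 °C
Reagents that add atoms: none
Why: Chemoselective borohydride reduction of the aryl aldehyde; the hindered, hydrogen-bonded salicylate ester and the trisubstituted alkene are inert.

Step 4
Reactants: 9 methyl 2-hydroxy-6-[2-(hydroxymethyl)-6-methoxy-4-methylphenoxy]-3-(3-methylbut-2-en-1-yl)benzoate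
Product: 10 2-hydroxy-6-[2-hydroxy-6-(hydroxymethyl)-4-methylphenoxy]-3-(3-methylbut-2-en-1-yl)benzoic acid
Conditions: EtSNa (8 equiv), degassed DMF, 125 °C; then aq. HCl to pH 3, 0 °C
Reagents that add atoms: none
Why: Thiolate SN2 dealkylation at both O-methyl carbons (the hindered ester first, then the aryl methyl ether), a purely basic method that spares the acid-sensitive ortho-prenylphenol, the diaryl ether and the benzylic alcohol.

Step 5
Reactants: 10 2-hydroxy-6-[2-hydroxy-6-(hydroxymethyl)-4-methylphenoxy]-3-(3-methylbut-2-en-1-yl)benzoic acid; 11 vinyl acetate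
Product: 12 6-[2-(acetoxymethyl)-6-hydroxy-4-methylphenoxy]-2-hydroxy-3-(3-methylbut-2-en-1-yl)benzoic acid (7-O-acetylsecopenicillide C)
Conditions: Novozym 435 (immobilised CAL-B), vinyl acetate (5 equiv), MTBE–THF, 35 °C
Reagents that add atoms: vinyl acetate 11, CC(=O)OC=C
Why: Lipase-catalysed irreversible transesterification acetylates only the primary benzylic alcohol, because phenols and the 2,6-disubstituted benzoic acid are not accepted by the enzyme, and tautomerisation of the released vinyl alcohol to acetaldehyde drives it to completion.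

**Compound list**
1 | 5-hydroxy-2,2-dimethyl-4H-1,3-benzodioxin-4-one (acetonide of 2,6-dihydroxybenzoic acid, catalogue compound) | CC1(C)OC(=O)c2c(O)cccc2O1 | starting material
2 | 2-hydroxy-3-methoxy-5-methylbenzaldehyde (catalogue compound) | COc1cc(C)cc(C=O)c1O | starting material
3 | iodomethane | CI | starting material
4 | 2-formyl-6-methoxy-4-methylphenyl 2,6-dihydroxybenzoate (depside aryl ester, present as its potassium phenoxide) | O=Cc1cc(C)cc(OC)c1OC(=O)c1c(O)cccc1O | intermediate
5 | 2-(2-formyl-6-methoxy-4-methylphenoxy)-6-hydroxybenzoic acid (diaryl ether acid, present as its potassium carboxylate) | OC(=O)c1c(O)cccc1Oc1c(C=O)cc(C)cc1OC | intermediate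
6 | methyl 2-(2-formyl-6-methoxy-4-methylphenoxy)-6-hydroxybenzoate | COC(=O)c1c(O)cccc1Oc1c(C=O)cc(C)cc1OC | intermediate
7 | 1-bromo-3-methylbut-2-ene (prenyl bromide) | CC(C)=CCBr | starting material
8 | methyl 6-(2-formyl-6-methoxy-4-methylphenoxy)-2-hydroxy-3-(3-methylbut-2-en-1-yl)benzoate | COC(=O)c1c(O)c(CC=C(C)C)ccc1Oc1c(C=O)cc(C)cc1OC | intermediate
9 | methyl 2-hydroxy-6-[2-(hydroxymethyl)-6-methoxy-4-methylphenoxy]-3-(3-methylbut-2-en-1-yl)benzoate | COC(=O)c1c(O)c(CC=C(C)C)ccc1Oc1c(CO)cc(C)cc1OC | intermediate
10 | 2-hydroxy-6-[2-hydroxy-6-(hydroxymethyl)-4-methylphenoxy]-3-(3-methylbut-2-en-1-yl)benzoic acid | OC(=O)c1c(O)c(CC=C(C)C)ccc1Oc1c(CO)cc(C)cc1O | intermediate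
11 | vinyl acetate | CC(=O)OC=C | starting material
12 | 6-[2-(acetoxymethyl)-6-hydroxy-4-methylphenoxy]-2-hydroxy-3-(3-methylbut-2-en-1-yl)benzoic acid (7-O-acetylsecopenicillide C) | CC(=O)OCc1cc(C)cc(O)c1Oc1ccc(CC=C(C)C)c(O)c1C(=O)O | target

**Totals**
Total step count: 5. Longest linear sequence: 5 steps (1 → 6 → 8 → 9 → 10 → 12).

**Steps most likely to fail, with fallbacks**

Step 1 (the proposed new cascade). The acyl transfer from 1 to the hindered, weakly nucleophilic phenoxide of 2 may be slow, 1 may self-condense, or the Smiles step may stall with only one ortho-formyl activator. The fallback uses known chemistry, sets out from 2 and returns at 6. A carboxylate-assisted Ullmann ether synthesis of 2 with commercial 2-bromo-6-methoxybenzoic acid (CuI cat., K2CO3, DMF, 110 °C) gives 2-(2-formyl-6-methoxy-4-methylphenoxy)-6-methoxybenzoic acid F1. Esterification with MeI/K2CO3 gives methyl 2-(2-formyl-6-methoxy-4-methylphenoxy)-6-methoxybenzoate F2. BCl3 (CH2Cl2, −78 → 0 °C) then cleaves only the methyl ether that is chelated to the ester carbonyl and delivers 6.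

Step 2 (ortho-C-prenylation). O-prenylation, para attack or double alkylation may lower the yield. The fallback sets out from 6 and returns at 8, and replaces direct C-alkylation by an O-alkylation/sigmatropic sequence. Pd(PPh3)4-catalysed reaction of 6 with tert-butyl 2-methylbut-3-en-2-yl carbonate (THF, 0 °C) gives the tertiary allyl ether methyl 2-(2-formyl-6-methoxy-4-methylphenoxy)-6-[(2-methylbut-3-en-2-yl)oxy]benzoate F3. Heating (toluene, 110 °C, or cat. Eu(fod)3) triggers the aromatic Claisen rearrangement, which can deliver the allyl unit, inverted to prenyl, only to the one free ortho carbon, giving 8.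

Step 4 (global thiolate demethylation at 125 °C). The unactivated aryl methyl ether may resist cleavage, or the prenylated arene may suffer. The fallback sets out from 6 and returns at 10, and moves the ether cleavage ahead of the prenyl group. BBr3 (CH2Cl2, −78 → 0 °C) converts 6 into methyl 2-(2-formyl-6-hydroxy-4-methylphenoxy)-6-hydroxybenzoate F4. TBSCl/imidazole silylates only the non-chelated ring-A phenol, giving methyl 2-[2-(tert-butyldimethylsilyloxy)-6-formyl-4-methylphenoxy]-6-hydroxybenzoate F5. The conditions of step 2 then give methyl 6-[2-(tert-butyldimethylsilyloxy)-6-formyl-4-methylphenoxy]-2-hydroxy-3-(3-methylbut-2-en-1-yl)benzoate F6. The conditions of step 3 give methyl 6-[2-(tert-butyldimethylsilyloxy)-6-(hydroxymethyl)-4-methylphenoxy]-2-hydroxy-3-(3-methylbut-2-en-1-yl)benzoate F7. EtSNa in DMF at only 60 °C (ester methyl alone), followed by TBAF in THF, gives 10.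

**Further compounds**
F1 | step 1 | 2-(2-formyl-6-methoxy-4-methylphenoxy)-6-methoxybenzoic acid | OC(=O)c1c(OC)cccc1Oc1c(C=O)cc(C)cc1OC
F2 | step 1 | methyl 2-(2-formyl-6-methoxy-4-methylphenoxy)-6-methoxybenzoate | COC(=O)c1c(OC)cccc1Oc1c(C=O)cc(C)cc1OC
F3 | step 2 | methyl 2-(2-formyl-6-methoxy-4-methylphenoxy)-6-[(2-methylbut-3-en-2-yl)oxy]benzoate | COC(=O)c1c(OC(C)(C)C=C)cccc1Oc1c(C=O)cc(C)cc1OC
F4 | step 4 | methyl 2-(2-formyl-6-hydroxy-4-methylphenoxy)-6-hydroxybenzoate | COC(=O)c1c(O)cccc1Oc1c(C=O)cc(C)cc1O
F5 | step 4 | methyl 2-[2-(tert-butyldimethylsilyloxy)-6-formyl-4-methylphenoxy]-6-hydroxybenzoate | COC(=O)c1c(O)cccc1Oc1c(C=O)cc(C)cc1O[Si](C)(C)C(C)(C)C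
F6 | step 4 | methyl 6-[2-(tert-butyldimethylsilyloxy)-6-formyl-4-methylphenoxy]-2-hydroxy-3-(3-methylbut-2-en-1-yl)benzoate | COC(=O)c1c(O)c(CC=C(C)C)ccc1Oc1c(C=O)cc(C)cc1O[Si](C)(C)C(C)(C)C
F7 | step 4 | methyl 6-[2-(tert-butyldimethylsilyloxy)-6-(hydroxymethyl)-4-methylphenoxy]-2-hydroxy-3-(3-methylbut-2-en-1-yl)benzoate | COC(=O)c1c(O)c(CC=C(C)C)ccc1Oc1c(CO)cc(C)cc1O[Si](C)(C)C(C)(C)C
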